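# Proposed synthesis of the macrocyclic bis(bibenzyl) 19 by nitro-activated SNAr ring closure

## The problem

Compound 19 is a macrocyclic bis(bibenzyl) in which four benzene rings are closed into an 18-membered cycle by two CH2CH2 bridges and two diaryl ether oxygens, in the order ring A–CH2CH2–ring B–O–ring C–CH2CH2–ring D–O–ring A. Ring A carries the bridge ortho and a hydroxyl para to its ether oxygen, ring B is an unsubstituted para-phenylene, ring C carries a hydroxyl ortho and the bridge meta to its ether oxygen, and ring D is an unsubstituted meta-phenylene. There is no stereocentre, so nothing has to be controlled in space; the only geometric elements are stilbene double bonds that appear on the way and are erased by reduction. The task is therefore one of connectivity and ring closure: two different diaryl ether bonds must be made, each at one oxygen out of several, and one bond of the cycle must form against the entropy of an 18-membered ring. Neither ether carbon is activated in the target, since that of ring B lies para to an alkyl chain and that of ring A para to an oxygen. The hydroquinone-type ring A and the catechol-type ring C are easily oxidised as free phenols and therefore travel as ethers to the last step, while an aryl fluoride next to a nitro group tolerates neither strong nucleophiles nor hydrogenation over palladium. The enabling feature is that the ether carbon of ring B (C4, para to the bridge) has a CH neighbour (C3): a nitro group placed there makes a C4 fluoride a good electrophile for the ring C oxygen and can later be excised through the amine. In the same sense the ether carbon of ring A is ortho to the bridge carbon, which at the aldehyde level activates a fluoride and then becomes part of the bridge.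

## Retrosynthesis

**19 to 18.** The last bonds cut are the two O–CH3 bonds of the di-O-methyl ether 18. Methyl is preferred to benzyl or silyl on rings A and C because it must pass through carbonate at 140 °C, hydride, hydrogenation, a boron Lewis acid at low temperature and diazotisation. Both methyl groups fall in one Lewis acid operation that leaves aryl–O–aryl bonds alone. The gain is that no free phenol of ring A or ring C exists before the end.

**18 to 16 to 15.** The C–H at C3 of ring B is traced back to C–NH2 in aniline 16 and to C–NO2 in the nitro macrocycle 15. This adds a group in the backward direction, but it is what turns ring B into an electrophile. A formyl activator would have to be removed by decarbonylation and a metal π-complex would need a stoichiometric metal, whereas nitro leaves by reduction and hydrodediazoniation. The forward steps need a nitro reduction on a substrate with nothing else reducible, and a deamination that outpaces side reactions of the aryl diazonium ion.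

**15 to 14.** The key cut is the bond between C4 of ring B and the ring C oxygen. The other ether (ring A–O–ring D) is a poorer place to close the ring, because its only possible activator is the bridge carbon, which is already sp3 in any macrocyclic precursor. Cutting a CH2CH2 bridge would close the ring through a strained macrocyclic stilbene and add a reduction. The B–O–C bond alone offers a strong, removable activation at carbon and a uniquely addressable phenol at oxygen. The precursor 14 is an open chain of four rings with one free hydroxyl and one C–F bond. The forward reaction must favour ring closure over intermolecular substitution, which is asked of dilution at room temperature.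

**14 to 13 to 12 to 10 + 11.** The phenol of 14 is released last from the isopropyl ether 13. Isopropyl is chosen because it survives every base, hydride, hydrogenation and Brønsted acid step and is cleaved by a boron Lewis acid beside methyl ethers. The A–B bridge is cut at its central bond, first to the stilbene 12 and then by Wittig disconnection to phosphonium salt 10 and 4-fluoro-3-nitrobenzaldehyde 11. The ylide is placed on ring A because 11 is very electrophilic at carbonyl. The opposite polarity would need a benzylic ylide para to a labile fluoride, which could condense with itself. The fluoronitroarene thus enters at the last C–C bond formation and afterwards meets only carbonate, a metal-free reduction and a Lewis acid. The reduction of 12 must spare the nitro group and the C–F bond, which excludes palladium and hydrogen and calls for diimide.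

**10 to 9 to 8.** The phosphonium salt 10 comes from the benzylic alcohol 9 in one acid-mediated step, made possible by the acid-stable isopropyl ether. Alcohol 9 comes from aldehyde 8 by hydride reduction. The aldehyde is kept until the ether is in place because it is the activator of the next disconnection.

**8 to 6 + 7.** The A–O–D ether is cut at the ring A carbon, giving phenol 6 and 2-fluoro-5-methoxybenzaldehyde 7. The formyl group ortho to fluorine activates the substitution and then becomes the bridge carbon, so no atom is wasted. Cutting at the ring D carbon instead would need a metal-catalysed coupling of an unactivated aryl halide with a hydroquinone monoether. The forward reaction has to overcome the deactivating methoxy group para to fluorine, which calls for heat, and 6 offers a single hydroxyl.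

**6 to 5 to 2 + 4.** The C–D bridge is cut in the same way, to stilbene 5 and then to aldehyde 2 and phosphonium salt 4. Salt 4 is made in one step from 3-hydroxybenzyl alcohol 3 and keeps its phenol free, which is exactly the nucleophile needed for the next ether, so ring D is never protected. Aldehyde 2 is isovanillin 1 with its hydroxyl masked. No nitro group is present yet, so hydrogenation over palladium is allowed here.

## Roads not taken

Alternative 1: This road cuts through ring A itself, at the bond between the bridge-bearing carbon and its CH neighbour and at the bond between the ether-bearing carbon and its CH neighbour. In the forward sense methyl coumalate A2 and the internal aryl ynol ether A3 would undergo Diels–Alder addition and decarboxylative aromatisation to the benzoate A1. In A3 the ring D oxygen and the CH2CH2–ring B chain sit on the two alkyne carbons, and the pyrone A2 supplies the other four carbons of ring A together with the ester.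

- Merits: the polarisation of A2 and A3 fixes the regiochemistry, and ether and chain arrive together without any substitution at an arene. In this respect it is better than the chosen plan, whose step 5 forces a deactivated fluoride.
- Weak points: ring A emerges in A1 as an ester, whose carbon must be exchanged for oxygen over several steps, where the chosen plan buys that oxygen as the methoxy group of 7. A2 is a simple pyrone, but A3 needs a multi-step preparation and is acid-sensitive.
- Decisive drawback: the macrocycle is still open in A1. Ring B carries an unactivated bromide, so the ring-closing ether would have to come from a copper-mediated coupling at high temperature.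
- Comparison: this road spends its effort on a ring that can be purchased and postpones the real difficulty. Against its cleaner ring A ether the chosen plan sets a ring closure at room temperature and a copper-based fallback for step 5.

Alternative 2: This road cuts two C–C bonds of ring B, C1–C6 and C2–C3, with C1 bearing the bridge and C4 the ether oxygen. The substrate A5 carries a buta-1,3-dien-2-yl group on the ring C oxygen and an ethynyl ketone on the benzylic carbon of ring A. Intramolecular cycloaddition would give the macrocyclic cyclohexadienyl ketone A4, forming ring B and the 18-membered ring together.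

- Merits: no leaving group, no base, and no bond to make at an unactivated arene carbon, since the ether oxygen is already in place as an enol ether. The para relation of acyl and oxygen follows from the diene and dienophile polarities.
- Weak points: diene and dienophile in A5 are held by a long, flexible tether with no bias towards the reactive conformation, so a thermal cycloaddition at high dilution would be slow. The aryloxy diene can dimerise or polymerise, and the ynone is enolisable and a Michael acceptor.
- After ring closure: A4 must still be aromatised and its ketone deoxygenated before demethylation, so the endgame is no shorter than the three steps needed to remove nitro and methyl groups here.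
- Comparison: the idea is more convergent in bond count, but macrocyclising cycloadditions of this kind are poorly secured. The chosen plan offers a ring closure with a close reaction-type analogy and routine neighbours.

Alternative 3: This road cuts the same B–O–C ether on the other side, at the ring C carbon. The bis(dihalophenol) A7 has a 2,6-dichlorophenol as ring B and a 2,6-dibromophenol as ring C. Oxidation with Tl(NO3)3 in methanol and reductive work-up with zinc and acetic acid would join the ring B oxygen to a bromine-bearing ortho carbon of ring C, giving the trihalogenated macrocycle A6.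

- Merits: the ring C hydroxyl emerges free in A6 without a protecting group. The halogens fall in one hydrogenolysis, so only two steps follow ring closure against three in the chosen plan. Here this road is better.
- Weak points: ring A of A7 is a hydroquinone diether, one of the arene types that trivalent thallium oxidises readily. Two phenols compete for oxidation and are told apart only by their halogens. The reagent is a stoichiometric, highly toxic thallium salt, and four halogens must be carried through two stilbene reductions that may not use palladium.
- Comparison: the chosen plan sets against the shorter endgame a redox-neutral closure with one nucleophile and one electrophile, which does not endanger ring A.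

Key step: step 11

Remark: the Wittig products 5 and 12 are expected as E/Z mixtures and are carried on as such, since both isomers give the same saturated bridge; their SMILES are written without alkene geometry.

## Route

Step 1
Reactants: 1 isovanillin (3-hydroxy-4-methoxybenzaldehyde)
Product: 2 4-methoxy-3-(propan-2-yloxy)benzaldehyde
Conditions: 2-bromopropane, K2CO3, DMF, 70 °C
Reagents that add atoms: 2-bromopropane, CC(C)Br
Why: Williamson ether synthesis on the only hydroxyl; the isopropyl ether should survive every later base, hydride, hydrogenation and Brønsted acid step and remain removable beside methyl ethers.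

Step 2
Reactants: 3 3-hydroxybenzyl alcohol
Product: 4 [(3-hydroxyphenyl)methyl]triphenylphosphonium bromide
Conditions: PPh3·HBr, MeCN, reflux
Reagents that add atoms: triphenylphosphine hydrobromide, Br.c1ccc(cc1)P(c1ccccc1)c1ccccc1
Why: Acid-mediated substitution of a benzylic alcohol by triphenylphosphine; the phenol does not react and stays free for the later ether formation.

Step 3
Reactants: 2 4-methoxy-3-(propan-2-yloxy)benzaldehyde; 4 [(3-hydroxyphenyl)methyl]triphenylphosphonium bromide
Product: 5 3-{2-[4-methoxy-3-(propan-2-yloxy)phenyl]ethenyl}phenol (E/Z mixture)
Conditions: t-BuOK (2.2 equiv), THF, 0 °C to rt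
Reagents that add atoms: none
Why: Wittig olefination with a semi-stabilised benzylic ylide; the second equivalent of base covers the phenol, and the alkene geometry is irrelevant because the double bond is reduced next.

Step 4
Reactants: 5 3-{2-[4-methoxy-3-(propan-2-yloxy)phenyl]ethenyl}phenol
Product: 6 3-{2-[4-methoxy-3-(propan-2-yloxy)phenyl]ethyl}phenol
Conditions: H2 (1 atm), 10% Pd/C, EtOAc, rt
Reagents that add atoms: none
Why: Heterogeneous catalytic hydrogenation of a stilbene; aryl ethers, the isopropyl ether and the phenol are inert.

Step 5
Reactants: 6 3-{2-[4-methoxy-3-(propan-2-yloxy)phenyl]ethyl}phenol; 7 2-fluoro-5-methoxybenzaldehyde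
Product: 8 5-methoxy-2-(3-{2-[4-methoxy-3-(propan-2-yloxy)phenyl]ethyl}phenoxy)benzaldehyde
Conditions: K2CO3, DMF, 140 °C
Reagents that add atoms: none
Why: Intermolecular SNAr (addition–elimination) at a fluoride activated by the ortho formyl group; the para methoxy group slows the addition, hence the temperature, and 6 has only one nucleophilic oxygen.

Step 6
Reactants: 8 5-methoxy-2-(3-{2-[4-methoxy-3-(propan-2-yloxy)phenyl]ethyl}phenoxy)benzaldehyde
Product: 9 [5-methoxy-2-(3-{2-[4-methoxy-3-(propan-2-yloxy)phenyl]ethyl}phenoxy)phenyl]methanol
Conditions: NaBH4, MeOH/THF, 0 °C
Reagents that add atoms: none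
Why: Borohydride reduction of an aryl aldehyde to the benzylic alcohol; no other reducible group is present.

Step 7
Reactants: 9 [5-methoxy-2-(3-{2-[4-methoxy-3-(propan-2-yloxy)phenyl]ethyl}phenoxy)phenyl]methanol
Product: 10 {[5-methoxy-2-(3-{2-[4-methoxy-3-(propan-2-yloxy)phenyl]ethyl}phenoxy)phenyl]methyl}triphenylphosphonium bromide
Conditions: PPh3·HBr, MeCN, reflux
Reagents that add atoms: triphenylphosphine hydrobromide, Br.c1ccc(cc1)P(c1ccccc1)c1ccccc1
Why: Direct phosphonium salt formation from a benzylic alcohol under mild Brønsted acid; methyl, isopropyl and diaryl ethers are stable to this acid.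

Step 8
Reactants: 10 {[5-methoxy-2-(3-{2-[4-methoxy-3-(propan-2-yloxy)phenyl]ethyl}phenoxy)phenyl]methyl}triphenylphosphonium bromide; 11 4-fluoro-3-nitrobenzaldehyde
Product: 12 1-fluoro-4-{2-[5-methoxy-2-(3-{2-[4-methoxy-3-(propan-2-yloxy)phenyl]ethyl}phenoxy)phenyl]ethenyl}-2-nitrobenzene (E/Z mixture)
Conditions: K2CO3, 18-crown-6 (cat.), CH2Cl2, reflux
Reagents that add atoms: none
Why: Wittig olefination under solid–liquid phase transfer; the weak carbonate base generates the ylide in low concentration beside a very electrophilic aldehyde, so carbonyl addition should outpace attack at the C–F carbon.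

Step 9
Reactants: 12 1-fluoro-4-{2-[5-methoxy-2-(3-{2-[4-methoxy-3-(propan-2-yloxy)phenyl]ethyl}phenoxy)phenyl]ethenyl}-2-nitrobenzene
Product: 13 1-fluoro-4-{2-[5-methoxy-2-(3-{2-[4-methoxy-3-(propan-2-yloxy)phenyl]ethyl}phenoxy)phenyl]ethyl}-2-nitrobenzene
Conditions: TsNHNH2, NaOAc, THF/H2O, reflux
Reagents that add atoms: none
Why: Diimide reduction, a concerted transfer of two hydrogens to the C=C bond; unlike hydrogenation over palladium it leaves the nitro group and the aryl fluoride untouched.

Step 10
Reactants: 13 1-fluoro-4-{2-[5-methoxy-2-(3-{2-[4-methoxy-3-(propan-2-yloxy)phenyl]ethyl}phenoxy)phenyl]ethyl}-2-nitrobenzene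
Product: 14 5-[2-(3-{2-[2-(4-fluoro-3-nitrophenyl)ethyl]-4-methoxyphenoxy}phenyl)ethyl]-2-methoxyphenol
Conditions: BCl3, CH2Cl2, −78 to 0 °C
Reagents that add atoms: none
Why: Lewis acid dealkylation; the secondary isopropyl group leaves by an ionising pathway much faster than methyl, so both methyl ethers, the diaryl ether and the fluoronitroarene should remain.

Step 11
Reactants: 14 5-[2-(3-{2-[2-(4-fluoro-3-nitrophenyl)ethyl]-4-methoxyphenoxy}phenyl)ethyl]-2-methoxyphenol
Product: 15 macrocyclic nitro diaryl ether (18-membered ring A–CH2CH2–B–O–C–CH2CH2–D–O–A; OMe on ring A para and on ring C ortho to the ether oxygens; NO2 on ring B ortho to its ether oxygen)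
Conditions: K2CO3, DMF, slow addition to 0.005 M, rt
Reagents that add atoms: none
Why: Carbonate deprotonates the only free hydroxyl, the ring C phenol, and the phenoxide adds to the fluorine-bearing C4 of ring B to give a Meisenheimer anion whose charge is taken up by the ortho nitro group; loss of fluoride then gives the diaryl ether (addition–elimination, SNAr). The closest known reaction type is the intramolecular SNAr macro-etherification of phenoxides on 4-fluoro-3-nitrophenyl units, which closes diaryl ether macrocycles of comparable size at or near room temperature. The 18-membered ring is closed end to end by oxygen–carbon bond formation at an sp2 carbon, the chain being turned by the meta-linked ring D and the ortho-linked ring A. No stereocentre is formed; if rotation of the nitrated ring B were slow, the product would only be a racemic pair of conformers that merge once the nitro group is gone. The selectivity needed is ring closure over intermolecular substitution, which is secured by slow addition to a dilute suspension of base so that the phenoxide concentration stays low. Chemoselectivity is built into the substrate: every other oxygen is a methyl or diaryl ether, and the only carbon activated for substitution bears fluorine, which is displaced far faster than the nitro group itself.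

Step 12
Reactants: 15 macrocyclic nitro diaryl ether
Product: 16 macrocyclic aniline (NH2 in place of NO2 on ring B)
Conditions: H2 (1 atm), 10% Pd/C, EtOAc/EtOH, rt
Reagents that add atoms: none
Why: Catalytic hydrogenation of a nitroarene to the aniline; after ring closure no other reducible group remains.

Step 13
Reactants: 16 macrocyclic aniline
Product: 18 di-O-methyl ether of the target macrocycle, via macrocyclic arenediazonium chloride 17 (not isolated)
Conditions: NaNO2, aq. HCl, THF, 0 °C; then 50% aq. H3PO2, 0 °C to rt
Reagents that add atoms: none
Why: Diazotisation followed by hydrodediazoniation with hypophosphorous acid, a radical chain in which the aryl radical takes hydrogen from the P–H bond; this is the standard way to excise a nitro activator after SNAr ether formation.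

Step 14
Reactants: 18 di-O-methyl ether of the target macrocycle
Product: 19 target macrocyclic bis(bibenzyl) (OH on ring A para to its ether oxygen, OH on ring C ortho to its ether oxygen)
Conditions: BBr3, CH2Cl2, −78 °C to rt
Reagents that add atoms: none
Why: Lewis acid demethylation of aryl methyl ethers by bromide attack on the boron-activated methyl group; the aryl–O–aryl bonds have no sp3 carbon to attack and should survive.

## Compound list

1 | isovanillin (3-hydroxy-4-methoxybenzaldehyde) | COc1ccc(C=O)cc1O | starting material
2 | 4-methoxy-3-(propan-2-yloxy)benzaldehyde | COc1ccc(C=O)cc1OC(C)C | intermediate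
3 | 3-hydroxybenzyl alcohol | OCc1cccc(O)c1 | starting material
4 | [(3-hydroxyphenyl)methyl]triphenylphosphonium bromide | Oc1cccc(C[P+](c2ccccc2)(c2ccccc2)c2ccccc2)c1.[Br-] | intermediate
5 | 3-{2-[4-methoxy-3-(propan-2-yloxy)phenyl]ethenyl}phenol, E/Z mixture | COc1ccc(C=Cc2cccc(O)c2)cc1OC(C)C | intermediate
6 | 3-{2-[4-methoxy-3-(propan-2-yloxy)phenyl]ethyl}phenol | COc1ccc(CCc2cccc(O)c2)cc1OC(C)C | intermediate
7 | 2-fluoro-5-methoxybenzaldehyde | COc1ccc(F)c(C=O)c1 | starting material
8 | 5-methoxy-2-(3-{2-[4-methoxy-3-(propan-2-yloxy)phenyl]ethyl}phenoxy)benzaldehyde | COc1ccc(CCc2cccc(Oc3ccc(OC)cc3C=O)c2)cc1OC(C)C | intermediate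
9 | [5-methoxy-2-(3-{2-[4-methoxy-3-(propan-2-yloxy)phenyl]ethyl}phenoxy)phenyl]methanol | COc1ccc(CCc2cccc(Oc3ccc(OC)cc3CO)c2)cc1OC(C)C | intermediate
10 | {[5-methoxy-2-(3-{2-[4-methoxy-3-(propan-2-yloxy)phenyl]ethyl}phenoxy)phenyl]methyl}triphenylphosphonium bromide | COc1ccc(CCc2cccc(Oc3ccc(OC)cc3C[P+](c4ccccc4)(c4ccccc4)c4ccccc4)c2)cc1OC(C)C.[Br-] | intermediate
11 | 4-fluoro-3-nitrobenzaldehyde | O=Cc1ccc(F)c(c1)[N+](=O)[O-] | starting material
12 | 1-fluoro-4-{2-[5-methoxy-2-(3-{2-[4-methoxy-3-(propan-2-yloxy)phenyl]ethyl}phenoxy)phenyl]ethenyl}-2-nitrobenzene, E/Z mixture | COc1ccc(CCc2cccc(Oc3ccc(OC)cc3C=Cc4ccc(F)c(c4)[N+](=O)[O-])c2)cc1OC(C)C | intermediate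
13 | 1-fluoro-4-{2-[5-methoxy-2-(3-{2-[4-methoxy-3-(propan-2-yloxy)phenyl]ethyl}phenoxy)phenyl]ethyl}-2-nitrobenzene | COc1ccc(CCc2cccc(Oc3ccc(OC)cc3CCc4ccc(F)c(c4)[N+](=O)[O-])c2)cc1OC(C)C | intermediate
14 | 5-[2-(3-{2-[2-(4-fluoro-3-nitrophenyl)ethyl]-4-methoxyphenoxy}phenyl)ethyl]-2-methoxyphenol (open fluoronitroarene phenol) | COc1ccc(CCc2cccc(Oc3ccc(OC)cc3CCc4ccc(F)c(c4)[N+](=O)[O-])c2)cc1O | intermediate
15 | macrocyclic nitro diaryl ether, di-O-methyl ether (NO2 on ring B ortho to its ether oxygen) | COc1ccc2c(c1)CCc1ccc(c(c1)[N+](=O)[O-])Oc1cc(ccc1OC)CCc1cccc(c1)O2 | intermediate
16 | macrocyclic aniline, di-O-methyl ether (NH2 on ring B ortho to its ether oxygen) | COc1ccc2c(c1)CCc1ccc(c(N)c1)Oc1cc(ccc1OC)CCc1cccc(c1)O2 | intermediate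
17 | macrocyclic arenediazonium chloride, di-O-methyl ether | COc1ccc2c(c1)CCc1ccc(c(c1)[N+]#N)Oc1cc(ccc1OC)CCc1cccc(c1)O2.[Cl-] | intermediate (not isolated)
18 | di-O-methyl ether of the target macrocycle | COc1ccc2c(c1)CCc1ccc(cc1)Oc1cc(ccc1OC)CCc1cccc(c1)O2 | intermediate
19 | target macrocyclic bis(bibenzyl) | Oc1ccc2c(c1)CCc1ccc(cc1)Oc1cc(ccc1O)CCc1cccc(c1)O2 | target

## Step count and least certain steps

Total: 14 steps. Longest linear sequence: 13 steps (steps 1 and 3 to 14 from isovanillin 1; equally steps 2 to 14 from 3).

**Step 11 (key step).** The likeliest failure is intermolecular substitution leading to cyclic dimers and oligomers. The open chain of 14 is flexible and nothing but dilution favours the 18-membered closure. The fallback gives up closure at the ether and closes the ring at the A–B bridge instead. It sets out from aldehyde 8, whose isopropyl ether would be cleaved with BCl3 to give 2-{3-[2-(3-hydroxy-4-methoxyphenyl)ethyl]phenoxy}-5-methoxybenzaldehyde F1. Intermolecular SNAr of its phenoxide on 4-fluorobenzaldehyde (K2CO3, DMF, 120 °C) would give the dialdehyde 2-(3-{2-[3-(4-formylphenoxy)-4-methoxyphenyl]ethyl}phenoxy)-5-methoxybenzaldehyde F2. Intramolecular McMurry coupling with low-valent titanium from TiCl4 and Zn in THF under high dilution would give the macrocyclic stilbene di-O-methyl ether F3. Hydrogenation over 10% Pd/C would return the route at 18, with no nitro group to remove.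

**Step 5.** The likeliest failure is incomplete substitution with slow decomposition of the aldehyde at 140 °C, because the methoxy group para to fluorine lowers the electrophilicity of 7. The fallback replaces SNAr by an Ullmann ether coupling. It sets out from phenol 6, which would be coupled with methyl 2-bromo-5-methoxybenzoate (CuI, picolinic acid, K3PO4, DMSO, 90 °C) to give methyl 5-methoxy-2-(3-{2-[4-methoxy-3-(propan-2-yloxy)phenyl]ethyl}phenoxy)benzoate F4. Reduction with LiAlH4 would return the route at alcohol 9.

**Step 8.** The likeliest failure is slow ylide formation from the electron-rich salt 10 under the weak base. This would leave time for displacement of fluoride by the ylide or for degradation of the aldehyde. The fallback uses a preformed phosphonate carbanion, so that no free base meets the fluoronitroarene. It sets out from alcohol 9, which CBr4 and PPh3 would convert to 2-(bromomethyl)-4-methoxy-1-(3-{2-[4-methoxy-3-(propan-2-yloxy)phenyl]ethyl}phenoxy)benzene F5. An Arbuzov reaction with P(OEt)3 would give diethyl {[5-methoxy-2-(3-{2-[4-methoxy-3-(propan-2-yloxy)phenyl]ethyl}phenoxy)phenyl]methyl}phosphonate F6. Deprotonation with NaH in THF and Horner–Wadsworth–Emmons reaction with 11 at low temperature would return the route at 12, mainly as the E isomer.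

**Step 9.** The likeliest failures are displacement of the activated fluoride by the sulfinate released from the hydrazide at reflux, and incomplete reduction of the conjugated E isomer while diimide disproportionates. The fallback moves the ring closure ahead of the reduction. It sets out from stilbene 12, which BCl3 would convert to 5-[2-(3-{2-[2-(4-fluoro-3-nitrophenyl)ethenyl]-4-methoxyphenoxy}phenyl)ethyl]-2-methoxyphenol F7. SNAr ring closure under the conditions of step 11 would give the macrocyclic nitrostilbene di-O-methyl ether F8. One hydrogenation over 10% Pd/C would then reduce the C=C bond and the nitro group together and return the route at aniline 16. The E isomer of F7 may close less readily than the Z isomer.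

## Further compounds

F1 | step 11 | 2-{3-[2-(3-hydroxy-4-methoxyphenyl)ethyl]phenoxy}-5-methoxybenzaldehyde | COc1ccc(CCc2cccc(Oc3ccc(OC)cc3C=O)c2)cc1O
F2 | step 11 | 2-(3-{2-[3-(4-formylphenoxy)-4-methoxyphenyl]ethyl}phenoxy)-5-methoxybenzaldehyde | COc1ccc(CCc2cccc(Oc3ccc(OC)cc3C=O)c2)cc1Oc1ccc(C=O)cc1
F3 | step 11 | macrocyclic stilbene di-O-methyl ether (C=C in the A–B bridge, no nitro group), E/Z | COc1ccc2c(c1)C=Cc1ccc(cc1)Oc1cc(ccc1OC)CCc1cccc(c1)O2
F4 | step 5 | methyl 5-methoxy-2-(3-{2-[4-methoxy-3-(propan-2-yloxy)phenyl]ethyl}phenoxy)benzoate | COc1ccc(CCc2cccc(Oc3ccc(OC)cc3C(=O)OC)c2)cc1OC(C)C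
F5 | step 8 | 2-(bromomethyl)-4-methoxy-1-(3-{2-[4-methoxy-3-(propan-2-yloxy)phenyl]ethyl}phenoxy)benzene | COc1ccc(CCc2cccc(Oc3ccc(OC)cc3CBr)c2)cc1OC(C)C
F6 | step 8 | diethyl {[5-methoxy-2-(3-{2-[4-methoxy-3-(propan-2-yloxy)phenyl]ethyl}phenoxy)phenyl]methyl}phosphonate | COc1ccc(CCc2cccc(Oc3ccc(OC)cc3CP(=O)(OCC)OCC)c2)cc1OC(C)C
F7 | step 9 | 5-[2-(3-{2-[2-(4-fluoro-3-nitrophenyl)ethenyl]-4-methoxyphenoxy}phenyl)ethyl]-2-methoxyphenol, E/Z | COc1ccc(CCc2cccc(Oc3ccc(OC)cc3C=Cc4ccc(F)c(c4)[N+](=O)[O-])c2)cc1O
F8 | step 9 | macrocyclic nitrostilbene di-O-methyl ether (C=C in the A–B bridge, NO2 on ring B), E/Z | COc1ccc2c(c1)C=Cc1ccc(c(c1)[N+](=O)[O-])Oc1cc(ccc1OC)CCc1cccc(c1)O2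
A1 | alternative 1 | methyl 4-aryloxy-3-(arylethyl)benzoate, ring A as benzoate | COC(=O)c1ccc(Oc2cccc(c2)CCc2ccc(OC)c(OCc3ccccc3)c2)c(c1)CCc1ccc(Br)cc1
A2 | alternative 1 | methyl coumalate | COC(=O)C1=COC(=O)C=C1
A3 | alternative 1 | internal aryl ynol ether (ring D–O–C≡C–CH2CH2–ring B bromide, ring C benzyl-protected) | COc1ccc(CCc2cccc(OC#CCCc3ccc(Br)cc3)c2)cc1OCc1ccccc1
A4 | alternative 2 | macrocyclic cyclohexadienyl ketone, ring B at the dihydro level | COc1ccc2c(c1)CC(=O)C1=CCC(=CC1)Oc1cc(ccc1OC)CCc1cccc(c1)O2
A5 | alternative 2 | open 2-aryloxybuta-1,3-diene ethynyl ketone | COc1ccc(Oc2cccc(CCc3ccc(OC)c(OC(=C)C=C)c3)c2)c(CC(=O)C#C)c1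
A6 | alternative 3 | trihalogenated macrocycle with free ring C phenol | COc1ccc2c(c1)CCc1cc(Cl)c(c(Cl)c1)Oc1cc(cc(Br)c1O)CCc1cccc(c1)O2
A7 | alternative 3 | open bis(dihalophenol) (2,6-dichlorophenol as ring B, 2,6-dibromophenol as ring C) | COc1ccc(Oc2cccc(CCc3cc(Br)c(O)c(Br)c3)c2)c(CCc2cc(Cl)c(O)c(Cl)c2)c1
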